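The target is a twofold-symmetric dimer: two identical bibenzyl halves share one methylene carbon, bonded on each ring A (the 3-hydroxy-5-methoxyphenyl ring) to C2, the carbon between the chain-bearing C1 and the hydroxyl-bearing C3, para to OMe. The disconnection is the ArCH2–Ar bond. In one operation, the bromomagnesium phenoxide of the monomer takes up formaldehyde at C2, the resulting o-hydroxybenzyl alkoxide collapses to an o-quinone methide, and a second phenoxide adds through its own C2, joining the halves. The step exploits the C3 hydroxyl ortho to each bridge-bearing C2 as a magnesium anchor. The precursor is the monomeric bibenzyl phenol whose ring-B phenol is masked as a benzyl ether.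

Key step: step 2

Assumption: the target has no stereocentre and is achiral, so no stereocontrol is needed; compounds 1, 2 and 4 are taken as catalogue chemicals.

Ring labels used below: ring A = 3-hydroxy-5-methoxyphenyl ring (C1 carries the CH2CH2Ar chain, C3 the OH, C5 the OMe; C2 lies between C1 and C3, C4 between C3 and C5). Ring B = 4-oxy-3-methoxyphenyl ring.

Step 1
Reactants: 1 4-(benzyloxy)-3-methoxystyrene; 2 9-borabicyclo[3.3.1]nonane (9-BBN-H); 4 3-bromo-5-methoxyphenol
Product: 5 3-[2-(4-benzyloxy-3-methoxyphenyl)ethyl]-5-methoxyphenol, via alkylborane 3 (not isolated)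
Conditions: 1 + 2, THF, 0 °C to rt; then 4, PdCl2(dppf) (cat.), 3 M aq NaOH, THF, 65 °C; NH4Cl work-up
Reagents that add atoms: none
Why: Anti-Markovnikov hydroboration of the styrene gives the primary B-alkyl-9-BBN, which after hydroxide activation transmetalates to the arylpalladium formed by oxidative addition into the C–Br bond and reductively eliminates the sp3–sp2 bond (B-alkyl Suzuki–Miyaura coupling); the benzyl ether and the free phenol (as phenoxide) should tolerate the conditions.

Step 2
Reactants: 5 3-[2-(4-benzyloxy-3-methoxyphenyl)ethyl]-5-methoxyphenol (two molecules)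
Product: 8 2,2'-methylenebis{3-[2-(4-benzyloxy-3-methoxyphenyl)ethyl]-5-methoxyphenol}, via hydroxymethylphenol 6 (not isolated), via o-quinone methide 7 (not isolated)
Conditions: EtMgBr (1.0 equiv), Et2O, 0 °C to rt; solvent switch to toluene; (CH2O)n (0.5 equiv as CH2O), 110 °C; 1 M HCl work-up
Reagents that add atoms: paraformaldehyde (as formaldehyde), C=O
Why: The bromomagnesium phenoxide of 5 binds formaldehyde at magnesium and delivers it through a six-membered transition state to ring-A C2, giving the magnesium salt of 6; in hot non-coordinating toluene this loses Mg–OH to the magnesium-bound o-quinone methide 7, and a second phenoxide adds through its own C2 to the exocyclic CH2, forming the fragment-joining ArCH2–Ar bond before rearomatisation. The closest known reaction type is the ortho-specific condensation of bromomagnesium phenoxides with paraformaldehyde to 2,2'-methylenebisphenols (an o-quinone methide Friedel–Crafts alkylation), which also mirrors the presumed formaldehyde-equivalent biogenesis of methylene-bridged bibenzyls. No ring is closed and no stereocentre is formed. The step needs ortho-over-para selectivity, which chelation of the electrophile at the phenoxide magnesium should secure, and selectivity between the two ortho carbons, which the C5 methoxy group should secure by making C2 (para to OMe) more nucleophilic than C4 (between OH and OMe), the usual preference of 3-alkoxyphenoxides in magnesium-mediated ortho-functionalisation. Ring B should stay out because its phenol is a benzyl ether (no phenoxide, no quinone methide) and the medium is not acidic; sub-stoichiometric formaldehyde, the absence of donor additives (no Oppenauer-type oxidation to the salicylaldehyde) and the lower reactivity of the remaining C4 sites should hold the reaction at the dimer.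

Step 3
Reactants: 8 2,2'-methylenebis{3-[2-(4-benzyloxy-3-methoxyphenyl)ethyl]-5-methoxyphenol}
Product: 9 2,2'-methylenebis{3-[2-(4-hydroxy-3-methoxyphenyl)ethyl]-5-methoxyphenol} (target)
Conditions: H2 (1 atm), 10% Pd/C, EtOAc–MeOH, rt
Reagents that add atoms: none
Why: Palladium-catalysed hydrogenolysis (O-debenzylation) should cleave both aryl benzyl ethers, while the methyl ethers, the phenols and the diarylmethane and bibenzyl C–C bonds are inert under these conditions.

Compound list
1 | 4-(benzyloxy)-3-methoxystyrene | C=Cc1ccc(OCc2ccccc2)c(OC)c1 | starting material
2 | 9-borabicyclo[3.3.1]nonane (9-BBN-H) | B1C2CCCC1CCC2 | starting material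
3 | B-[2-(4-benzyloxy-3-methoxyphenyl)ethyl]-9-borabicyclo[3.3.1]nonane | COc1cc(CCB2C3CCCC2CCC3)ccc1OCc1ccccc1 | intermediate (not isolated)
4 | 3-bromo-5-methoxyphenol | COc1cc(O)cc(Br)c1 | starting material
5 | 3-[2-(4-benzyloxy-3-methoxyphenyl)ethyl]-5-methoxyphenol | COc1cc(O)cc(CCc2ccc(OCc3ccccc3)c(OC)c2)c1 | intermediate
6 | 3-[2-(4-benzyloxy-3-methoxyphenyl)ethyl]-2-(hydroxymethyl)-5-methoxyphenol (magnesium-bound in the flask, shown neutral) | COc1cc(O)c(CO)c(CCc2ccc(OCc3ccccc3)c(OC)c2)c1 | intermediate (not isolated)
7 | 5-[2-(4-benzyloxy-3-methoxyphenyl)ethyl]-3-methoxy-6-methylidenecyclohexa-2,4-dien-1-one (magnesium-bound in the flask, shown neutral) | COC1=CC(=O)C(=C)C(CCc2ccc(OCc3ccccc3)c(OC)c2)=C1 | intermediate (not isolated)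
8 | 2,2'-methylenebis{3-[2-(4-benzyloxy-3-methoxyphenyl)ethyl]-5-methoxyphenol} | COc1cc(O)c(Cc2c(O)cc(OC)cc2CCc2ccc(OCc3ccccc3)c(OC)c2)c(CCc2ccc(OCc3ccccc3)c(OC)c2)c1 | intermediate
9 | 2,2'-methylenebis{3-[2-(4-hydroxy-3-methoxyphenyl)ethyl]-5-methoxyphenol} | COc1cc(O)c(Cc2c(O)cc(OC)cc2CCc2ccc(O)c(OC)c2)c(CCc2ccc(O)c(OC)c2)c1 | target

Total step count: 3
Longest linear sequence: 3 steps (1 to 5 to 8 to 9)

Steps most likely to fail

Step 2. What may go wrong: poor site selectivity between the two ortho carbons of ring A (bond formation through C4 in either C–C bond-forming event), and over-condensation of the product with further formaldehyde to higher oligomers. The fallback sets out from 5 and comes back at 8, and separates the two bond formations. Compound 5 would be ortho-formylated (MgCl2, Et3N, excess paraformaldehyde, MeCN, reflux) to 6-[2-(4-benzyloxy-3-methoxyphenyl)ethyl]-2-hydroxy-4-methoxybenzaldehyde F1, a stable compound at which the position of the new carbon can be proven and any isomer removed. Reduction with NaBH4 (MeOH–THF, 0 °C) should give the hydroxymethylphenol 6, here isolated. Compound 6 would then be heated in toluene with the bromomagnesium phenoxide made from an excess of 5 (EtMgBr), so that the fragment-joining bond forms as a cross-condensation with no free formaldehyde present; unreacted 5 would be recovered.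

Step 1. What may go wrong: slow oxidative addition into the electron-rich, phenoxide-bearing aryl bromide, so that protodeboronation of the alkylborane or β-hydride elimination of the alkylpalladium outruns the coupling. The fallback sets out from 1 and 4 and comes back at 5. A Mizoroki–Heck reaction (Pd(OAc)2, K2CO3, n-Bu4NBr, DMF, 100 °C) should give (E)-3-[2-(4-benzyloxy-3-methoxyphenyl)ethenyl]-5-methoxyphenol F2. The alkene would then be reduced with diimide (TsNHNH2, NaOAc, DME–H2O, reflux), which leaves the benzyl ether in place.

Step 3. What may go wrong: incomplete hydrogenolysis through catalyst poisoning by magnesium or palladium residues carried from the earlier steps, leaving mono-benzyl ether. The fallback sets out from 8 and comes back at 9, and makes no new compound (F0). It is a Lewis-acid debenzylation with BCl3 and pentamethylbenzene as cation scavenger (CH2Cl2, −78 °C), which should cleave aryl benzyl ethers in preference to aryl methyl ethers.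

Further compounds
F1 | step 2 | 6-[2-(4-benzyloxy-3-methoxyphenyl)ethyl]-2-hydroxy-4-methoxybenzaldehyde | COc1cc(O)c(C=O)c(CCc2ccc(OCc3ccccc3)c(OC)c2)c1
F2 | step 1 | (E)-3-[2-(4-benzyloxy-3-methoxyphenyl)ethenyl]-5-methoxyphenol | COc1cc(O)cc(/C=C/c2ccc(OCc3ccccc3)c(OC)c2)c1
F0 | step 3 | none | none
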